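## The problem

1. The target is a cyclohex‑2‑ene‑1,4‑dione, C1(=O)–C2H=C3H–C4(=O)–C5–C6H2. Its only ring stereocentre, the all‑carbon quaternary C5 (R), carries a CH2CO2Me arm (C7, C8) and a C16 tetraprenyl chain (C1′–C16′). The chain has three E‑trisubstituted olefins and an anti 12′S,13′R diol that is allylic on both sides.
2. C5 is the hard centre. Its substituents are C(=O), ring CH2C(=O), CH2C(=O)OMe and CH2CH=C, so two of them differ only at the third atom. No other stereocentre lies within eleven bonds, so substrate control is impossible and a wrong C5 epimer would be inseparable.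
3. The ring is the blocked keto tautomer of a hydroquinone. Any intermediate with hydrogen at C5 together with the C2=C3 bond aromatises, so C5 must be quaternary before the enedione is unveiled, and the base‑labile, electrophilic enedione should appear late.
4. The chain must be joined at C5–C1′ without loss of the 2′E geometry. This argues for SN2 alkylation by an allylic bromide, not π‑allyl or sigmatropic delivery. The skipped polyene and the bis‑allylic diol tolerate neither strong acid nor dissolving metal.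
5. C12′ and C13′ can control each other but not C5, and C5 cannot control them.
6. The feature used here: C5 carries two CH2–C(=O) arms, C6–C1 in the ring and C7–C8 in the ester. A bond between C2 and C8 makes them two equivalent bridges of a bicyclo[2.2.2]octane‑2,5,8‑trione (bridgeheads C5 and C2, third bridge C4(=O)–C3H2). Its core has a mirror plane through C5, C4, C3 and C2, so C5 is no stereocentre and C1/C8 are the enantiotopic carbonyls of a non‑enolisable β‑diketone.

## Retrosynthesis

**21 ⇒ 20 ⇒ 18 (end game).** The diol is carried as its cis‑acetonide 20. The C2=C3 bond is taken back to the saturated 1,4‑dione 18. In 18 dehydrogenation can only give C2=C3, because C5 has no hydrogen and neither ketone can be desaturated toward C5 or C6. The forward steps must avoid alkoxide bases: Dieckmann closure of 18 back to 16 and re‑opening would racemise C5.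

**18 ⇐ 17 ⇐ 16 (key disconnection: the C2–C8 bond is added).** Cutting C5–C1′ or C5–C7 of 18 directly would need an enantioselective alkylation at a carbon whose groups are nearly alike. Adding C2–C8 instead removes the stereocentre: trione 16 has no stereocentre in its carbocyclic part. The forward reaction must hydrate one of two enantiotopic carbonyls and break its bond to C2 (retro‑Claisen), which is what a β‑diketone hydrolase does. This one step creates C5, opens the bicycle to the 1,4‑dione ring and frees the acetic acid arm.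

**16 ⇐ 15 ⇐ 14 (bond C2–C3).** The third bridge is closed by intramolecular C‑alkylation of the symmetrical cyclohexane‑1,3‑dione 15 by its own chloroacetyl group. Because 15 is symmetrical there is no regiochemistry. 15 comes from the bis(methyl enol ether) 14 by mild acid hydrolysis.

**14 ⇐ 12 (bond C3–C4).** The chloromethyl ketone arises by one‑carbon homologation of methyl ester 12 with a chloromethyl carbenoid. The ester carbon becomes C4 and the new carbon becomes C3.

**12 ⇐ 10 + 9 (bond C5–C1′, fragment union).** Birch reduction–alkylation of methyl 3,5‑dimethoxybenzoate 10 with allylic bromide 9. The arene supplies C5 (ipso), C4 (ester carbon), C6/C7 (ortho carbons), C1/C8 (methoxy‑bearing carbons) and C2 (para carbon), all at the right oxidation level. The union is an SN2 reaction at C1′, so the 2′E geometry is kept, and it creates no stereocentre.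

**9 ⇐ 8 ⇐ 7 ⇐ 6 ⇐ 3 ⇐ 2 ⇐ 1 (side chain).** Bromide 9 comes from alcohol 8. The C14′=C15′ terminus comes from cross‑metathesis of vinyl compound 7, the acetonide of triol 6. The C12′–C13′ bond and both carbinol centres come from an anti‑selective γ‑silylallylboration/oxidation of enal 3. Enal 3 comes from (2E,6E)‑farnesyl acetate 1 via allylic oxidation to 2. All three E‑olefins are bought with farnesol.

## Roads not taken

**Alternative 1: biomimetic dearomatising alkylation (the obvious route).** Cut C5–C1′ on the aromatic level: the phenoxide of methyl homogentisate A1 is C‑alkylated at the ipso carbon by 9 to give enedione A2 after tautomerisation. A1 offers two oxygens (on C1 and C4) and three unsubstituted ring carbons (C2, C3, C6); attack there is sterically favoured and ends in a stable aromatic product. Attack at the substituted carbon is the least likely, and nothing in the step controls C5, so A2 would be an inseparable C5 epimer pair. The chosen plan alkylates an ester enolate that can only react at the ipso carbon, and sets C5 in a separate, group‑selective step.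

**Alternative 2: decarboxylative asymmetric allylation through an ester tether.** Cut C5–C1′ and tie the chain alcohol to the ring as β‑ketoester A3. A palladium‑catalysed decarboxylative allylic alkylation would give A4, and ketal hydrolysis then 20. This is short, but the allyl unit is 3,3‑disubstituted. Terminal substitution slows the inner‑sphere C–C bond formation that gives high selectivity with allyl and 2‑substituted allyl groups. It also opens linear/branched and E/Z leakage through σ‑allyl isomerisation at C3′. The catalyst would have to tell CH2CO2Me from ring CH2 on the enolate. In the chosen plan the geometry comes from SN2 and the configuration from enzymatic group selection, so the two demands are separated.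

**Alternative 3: temporary γ‑lactone and a sacrificial C4 carbinol.** Cut C5–C7: C4 is kept as a carbinol (set by Corey–Bakshi–Shibata reduction) and esterified as malonate A5. Intramolecular Michael addition gives the cis‑fused lactone A6. Krapcho decarboxylation, lactone opening, oxidation of C4–OH and dehydrogenation follow. This needs an external chiral reagent, about five more steps, and a base‑mediated Michael addition on a γ‑acyloxy enone whose C1′ methylene is vinylogously acidic. The lactone also tends to re‑close. The chosen plan has one stereo‑defining step and no protecting group on the ring.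

Key step: step 11

Notation and one assumption: Ch = (2E,6E,10E)‑11‑[(4S,5R)‑2,2‑dimethyl‑5‑(2‑methylprop‑1‑en‑1‑yl)‑1,3‑dioxolan‑4‑yl]‑3,7‑dimethyldodeca‑2,6,10‑trien‑1‑yl (the acetonide‑protected side chain, attached through C1′). It is assumed that (2E,6E)‑farnesyl acetate, methyl 3,5‑dimethoxybenzoate, allyl(diisopropylamino)dimethylsilane and (+)‑Ipc2BOMe are purchased.

## Route

Step 1
Reactants: 1 (2E,6E)‑farnesyl acetate
Product: 2 (2E,6E,10E)‑12‑hydroxy‑3,7,11‑trimethyldodeca‑2,6,10‑trien‑1‑yl acetate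
Conditions: SeO2 (0.3 equiv), t‑BuOOH (70% aq., 3 equiv), salicylic acid (0.1 equiv), CH2Cl2, 0 °C to rt
Reagents that add atoms: selenium dioxide, O=[Se]=O (catalytic oxygen carrier); tert‑butyl hydroperoxide, CC(C)(C)OO (stoichiometric oxygen source)
Why: Catalytic SeO2 allylic oxidation (ene reaction then [2,3] shift) is selective for the E‑methyl of the terminal trisubstituted olefin, so the 10E geometry of the new allylic alcohol follows from the mechanism; the allylic acetate protects C1′.

Step 2
Reactants: 2 (2E,6E,10E)‑12‑hydroxy‑3,7,11‑trimethyldodeca‑2,6,10‑trien‑1‑yl acetate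
Product: 3 (2E,6E,10E)‑3,7,11‑trimethyl‑12‑oxododeca‑2,6,10‑trien‑1‑yl acetate
Conditions: Dess–Martin periodinane (1.2 equiv), NaHCO3, CH2Cl2, 0 °C to rt
Reagents that add atoms: none
Why: Dess–Martin oxidation of a primary allylic alcohol to the enal under buffered, non‑acidic conditions leaves the olefin geometry and the acetate untouched.

Step 3
Reactants: 3 (2E,6E,10E)‑3,7,11‑trimethyl‑12‑oxododeca‑2,6,10‑trien‑1‑yl acetate
Product: 6 (2E,6E,10E,12S,13R)‑3,7,11‑trimethylpentadeca‑2,6,10,14‑tetraene‑1,12,13‑triol, via borinate adduct 4 (not isolated), via diol acetate 5 (not isolated)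
Conditions: allyl(diisopropylamino)dimethylsilane, n‑BuLi, TMEDA, Et2O, 0 °C; (+)‑Ipc2BOMe [from (−)‑α‑pinene], −78 °C; BF3·OEt2; then 3, −78 °C; then 30% H2O2, KF, KHCO3, THF–MeOH, rt; then K2CO3 (cat.), MeOH, rt
Reagents that add atoms: allyl(diisopropylamino)dimethylsilane, C=CC[Si](C)(C)N(C(C)C)C(C)C (three carbons); hydrogen peroxide, OO (oxygen on C13′)
Why: Asymmetric γ‑silylallylboration followed by Tamao–Fleming oxidation: the (E)‑γ‑silylallyl‑diisopinocampheylborane adds through a closed chair transition state, which gives the anti relationship. By the usual facial model for these borane reagents the (−)‑α‑pinene‑derived ligands send the allyl group to the Re face of the enal, giving 12′S and hence 13′R; C–Si oxidation occurs with retention, and methanolysis removes the acetate in the same flask.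

Step 4
Reactants: 6 (2E,6E,10E,12S,13R)‑3,7,11‑trimethylpentadeca‑2,6,10,14‑tetraene‑1,12,13‑triol
Product: 7 (2E,6E,10E)‑11‑[(4S,5R)‑5‑ethenyl‑2,2‑dimethyl‑1,3‑dioxolan‑4‑yl]‑3,7‑dimethyldodeca‑2,6,10‑trien‑1‑ol
Conditions: 2,2‑dimethoxypropane (1.3 equiv), PPTS (0.05 equiv), CH2Cl2, 0 °C to rt; aqueous NH4Cl work‑up
Reagents that add atoms: 2,2‑dimethoxypropane, COC(C)(C)OC
Why: Transketalisation selects the 1,2‑diol (five‑membered cis‑dioxolane from the anti diol); any mixed ketal on the primary allylic alcohol is lost on work‑up.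

Step 5
Reactants: 7 (2E,6E,10E)‑11‑[(4S,5R)‑5‑ethenyl‑2,2‑dimethyl‑1,3‑dioxolan‑4‑yl]‑3,7‑dimethyldodeca‑2,6,10‑trien‑1‑ol
Product: 8 Ch–OH, (2E,6E,10E)‑11‑[(4S,5R)‑2,2‑dimethyl‑5‑(2‑methylprop‑1‑en‑1‑yl)‑1,3‑dioxolan‑4‑yl]‑3,7‑dimethyldodeca‑2,6,10‑trien‑1‑ol
Conditions: second‑generation Grubbs catalyst RuCl2(H2IMes)(PCy3)(=CHPh) (5 mol %), 2‑methylbut‑2‑ene (large excess)/CH2Cl2, 40 °C
Reagents that add atoms: 2‑methylbut‑2‑ene, CC=C(C)C
Why: Olefin cross‑metathesis of the only monosubstituted alkene with 2‑methylbut‑2‑ene; the three internal trisubstituted chain olefins are much slower partners and should be spectators at short reaction time. The gem‑dimethyl terminus has no geometry to control and no stereocentre is touched.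

Step 6
Reactants: 8 Ch–OH
Product: 9 Ch–Br, (2E,6E,10E)‑1‑bromo‑11‑[(4S,5R)‑2,2‑dimethyl‑5‑(2‑methylprop‑1‑en‑1‑yl)‑1,3‑dioxolan‑4‑yl]‑3,7‑dimethyldodeca‑2,6,10‑triene
Conditions: CBr4 (1.2 equiv), PPh3 (1.25 equiv), CH2Cl2, −30 to 0 °C; used crude
Reagents that add atoms: tetrabromomethane, BrC(Br)(Br)Br
Why: Appel bromination of a primary allylic alcohol under neutral conditions gives the primary bromide without allylic transposition and without touching the acetonide.

Step 7
Reactants: 10 methyl 3,5‑dimethoxybenzoate; 9 Ch–Br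
Product: 12 methyl 1‑Ch‑3,5‑dimethoxycyclohexa‑2,5‑diene‑1‑carboxylate, via potassium ester enolate 11 (not isolated)
Conditions: K (2.2 equiv), NH3 (l)/THF, t‑BuOH (1.0 equiv), −78 °C; penta‑1,3‑diene to discharge excess K; then 9 (0.9 equiv) in THF, −78 °C
Reagents that add atoms: none
Why: Birch reduction–alkylation: two electrons and one proton (para to the ester) give the cross‑conjugated ester enolate 11, which can only be alkylated at the ipso carbon. The SN2 reaction at C1′ keeps the 2′E geometry; the new quaternary carbon is not a stereocentre because its two ring arms are identical.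

Step 8
Reactants: 12 methyl 1‑Ch‑3,5‑dimethoxycyclohexa‑2,5‑diene‑1‑carboxylate
Product: 14 2‑chloro‑1‑(1‑Ch‑3,5‑dimethoxycyclohexa‑2,5‑dien‑1‑yl)ethan‑1‑one, via lithium hemiketal alkoxide 13 (not isolated)
Conditions: ICH2Cl (1.6 equiv), MeLi·LiBr (1.5 equiv, slow addition), THF, −78 °C; sat. NH4Cl quench at −78 °C
Reagents that add atoms: chloroiodomethane, ClCI
Why: Chloromethyllithium made in situ adds to the ester to give a tetrahedral alkoxide that is stable at −78 °C and collapses to the α‑chloroketone only on quench (one‑carbon homologation of esters to chloromethyl ketones); enol ethers, olefins and acetonide are inert to the carbenoid.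

Step 9
Reactants: 14 2‑chloro‑1‑(1‑Ch‑3,5‑dimethoxycyclohexa‑2,5‑dien‑1‑yl)ethan‑1‑one
Product: 15 5‑(chloroacetyl)‑5‑Ch‑cyclohexane‑1,3‑dione
Conditions: 0.1 M HCl (aq)/THF 1:4, 0 °C to rt; extractive work‑up
Reagents that add atoms: water, O
Why: The two isolated methyl enol ethers are hydrolysed by C‑protonation next to the quaternary carbon, far faster than the acetonide is cleaved at this acidity; the product is the symmetrical 1,3‑dione (as its enol).

Step 10
Reactants: 15 5‑(chloroacetyl)‑5‑Ch‑cyclohexane‑1,3‑dione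
Product: 16 1‑Ch‑bicyclo[2.2.2]octane‑2,5,8‑trione
Conditions: K2CO3 (anhydrous, 1.5 equiv), NaI (0.1 equiv), MeCN, 0.01 M, rt
Reagents that add atoms: none
Why: Intramolecular C‑alkylation of the 1,3‑dione enolate by the α‑chloroketone (6‑(enolendo)‑exo‑tet), closely related to the cyclisation of 5‑(2‑haloethyl)cyclohexane‑1,3‑diones to bicyclo[2.2.2]octane‑2,6‑diones. O‑alkylation would give a strained bridgehead enol ether; the dione is symmetrical, so the product keeps the local mirror plane. An anhydrous, non‑nucleophilic base is used because hydroxide or alkoxide would open 16.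

Step 11
Reactants: 16 1‑Ch‑bicyclo[2.2.2]octane‑2,5,8‑trione
Product: 17 2‑[(1R)‑1‑Ch‑2,5‑dioxocyclohexyl]acetic acid
Conditions: β‑diketone hydrolase (retro‑Claisenase of the crotonase superfamily, 6‑oxocamphor hydrolase type), potassium phosphate buffer (KH2PO4/K2HPO4, 50 mM, pH 7.0), 10% DMSO or hydroxypropyl‑β‑cyclodextrin, 25 °C
Reagents that add atoms: water, O
Why: β‑Diketone hydrolases of this family add water to one carbonyl of a non‑enolisable bicyclic β‑diketone and break the bond to the carbon between the two carbonyls, the leaving group being the enolate of the second ketone (enzymatic retro‑Claisen). The closest known case is the desymmetrisation of bicyclo[2.2.2]octane‑2,6‑dione to 2‑(3‑oxocyclohexyl)acetic acid with high enantioselectivity. No ring is closed: the C2–C8 bond is cut, which opens the bicycle to the cyclohexane‑1,4‑dione and frees the CH2CO2H arm. In 16 the bridgehead C5 is no stereocentre, because its two CH2C(=O) arms are related by the mirror plane through C5, C4, C3 and C2; the cut makes one arm the ring (C6–C1) and the other the side chain (C7–C8), so C5 becomes stereogenic in this step and nowhere else. Its configuration is set by the enzyme alone: water must add to the carbonyl on the pro‑R methylene arm of C5 to give 5R; the two carbonyls are enantiotopic within the bicycle and diastereotopic only through the remote chain centres, which cannot bias the choice. Chemoselectivity comes from the substrate: only the two carbonyls flanking C2 can expel a stabilised carbanion, the C4 ketone cannot fragment, and since C2–H is at a bridgehead the diketone cannot enolise, so no racemic background path exists at pH 7. The chain sits on the bridgehead remote from the reacting face and can point to solvent; a panel of wild‑type and engineered hydrolases of both enantiopreferences is to be screened.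

Step 12
Reactants: 17 2‑[(1R)‑1‑Ch‑2,5‑dioxocyclohexyl]acetic acid
Product: 18 methyl 2‑[(1R)‑1‑Ch‑2,5‑dioxocyclohexyl]acetate
Conditions: TMSCHN2 (1.2 equiv), MeOH/toluene 1:4, 0 °C
Reagents that add atoms: (trimethylsilyl)diazomethane, C[Si](C)(C)C=[N+]=[N-]
Why: Neutral esterification of the carboxylic acid by diazoalkane; bases and alkoxides are avoided because Dieckmann closure of 18 back to 16 and re‑opening would erase the configuration at C5.

Step 13
Reactants: 18 methyl 2‑[(1R)‑1‑Ch‑2,5‑dioxocyclohexyl]acetate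
Product: 20 methyl 2‑[(1R)‑1‑Ch‑2,5‑dioxocyclohex‑3‑en‑1‑yl]acetate, via bis(silyl enol ether) 19 (not isolated)
Conditions: TMSOTf (2.5 equiv), Et3N (4 equiv), CH2Cl2, 0 °C; then Pd(OAc)2 (1.1 equiv), MeCN, rt
Reagents that add atoms: none
Why: Ito–Saegusa oxidation: the C4 ketone can enolise only toward C3, and an enol ether of C1 toward C6 has no β‑hydrogen (C5 is quaternary), so every enol ether that forms leads to the single possible enedione with C2=C3. Soft enolisation with amine and silyl triflate avoids free enolates that could close back to 16.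

Step 14
Reactants: 20 methyl 2‑[(1R)‑1‑Ch‑2,5‑dioxocyclohex‑3‑en‑1‑yl]acetate
Product: 21 methyl 2‑[(1R)‑1‑[(2E,6E,10E,12S,13R)‑12,13‑dihydroxy‑3,7,11,15‑tetramethylhexadeca‑2,6,10,14‑tetraen‑1‑yl]‑2,5‑dioxocyclohex‑3‑en‑1‑yl]acetate
Conditions: AcOH/H2O/THF 3:1:1, 35 °C
Reagents that add atoms: none
Why: Acid‑catalysed acetal hydrolysis runs through the dialkoxycarbenium ion at the acetal carbon, not through allylic C–O ionisation, so the anti diol should be released without transposition; the enedione tolerates weak aqueous acid.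

## Compound list

1 | (2E,6E)‑farnesyl acetate | CC(=O)OC/C=C(\C)CC/C=C(\C)CCC=C(C)C | starting material
2 | (2E,6E,10E)‑12‑hydroxy‑3,7,11‑trimethyldodeca‑2,6,10‑trien‑1‑yl acetate | CC(=O)OC/C=C(\C)CC/C=C(\C)CC/C=C(\C)CO | intermediate
3 | (2E,6E,10E)‑3,7,11‑trimethyl‑12‑oxododeca‑2,6,10‑trien‑1‑yl acetate | CC(=O)OC/C=C(\C)CC/C=C(\C)CC/C=C(\C)C=O | intermediate
4 | (2E,6E,10E,12S,13R)‑12‑[(diisopinocampheylboryl)oxy]‑13‑[(diisopropylamino)dimethylsilyl]‑3,7,11‑trimethylpentadeca‑2,6,10,14‑tetraen‑1‑yl acetate | CC(=O)OC/C=C(\C)CC/C=C(\C)CC/C=C(\C)[C@H](OB([C@H]1C[C@H]2C[C@@H]([C@@H]1C)C2(C)C)[C@H]1C[C@H]2C[C@@H]([C@@H]1C)C2(C)C)[C@H]([Si](C)(C)N(C(C)C)C(C)C)C=C | intermediate (not isolated)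
5 | (2E,6E,10E,12S,13R)‑12,13‑dihydroxy‑3,7,11‑trimethylpentadeca‑2,6,10,14‑tetraen‑1‑yl acetate | CC(=O)OC/C=C(\C)CC/C=C(\C)CC/C=C(\C)[C@H](O)[C@H](O)C=C | intermediate (not isolated)
6 | (2E,6E,10E,12S,13R)‑3,7,11‑trimethylpentadeca‑2,6,10,14‑tetraene‑1,12,13‑triol | OC/C=C(\C)CC/C=C(\C)CC/C=C(\C)[C@H](O)[C@H](O)C=C | intermediate
7 | (2E,6E,10E)‑11‑[(4S,5R)‑5‑ethenyl‑2,2‑dimethyl‑1,3‑dioxolan‑4‑yl]‑3,7‑dimethyldodeca‑2,6,10‑trien‑1‑ol | OC/C=C(\C)CC/C=C(\C)CC/C=C(\C)[C@@H]1OC(C)(C)O[C@@H]1C=C | intermediate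
8 | Ch–OH, (2E,6E,10E)‑11‑[(4S,5R)‑2,2‑dimethyl‑5‑(2‑methylprop‑1‑en‑1‑yl)‑1,3‑dioxolan‑4‑yl]‑3,7‑dimethyldodeca‑2,6,10‑trien‑1‑ol | OC/C=C(\C)CC/C=C(\C)CC/C=C(\C)[C@@H]1OC(C)(C)O[C@@H]1C=C(C)C | intermediate
9 | Ch–Br, (2E,6E,10E)‑1‑bromo‑11‑[(4S,5R)‑2,2‑dimethyl‑5‑(2‑methylprop‑1‑en‑1‑yl)‑1,3‑dioxolan‑4‑yl]‑3,7‑dimethyldodeca‑2,6,10‑triene | BrC/C=C(\C)CC/C=C(\C)CC/C=C(\C)[C@@H]1OC(C)(C)O[C@@H]1C=C(C)C | intermediate
10 | methyl 3,5‑dimethoxybenzoate | COC(=O)c1cc(OC)cc(OC)c1 | starting material
11 | potassium enolate of methyl 3,5‑dimethoxycyclohexa‑2,5‑diene‑1‑carboxylate | COC([O-])=C1C=C(OC)CC(OC)=C1.[K+] | intermediate (not isolated)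
12 | methyl 1‑Ch‑3,5‑dimethoxycyclohexa‑2,5‑diene‑1‑carboxylate | COC(=O)C1(C/C=C(\C)CC/C=C(\C)CC/C=C(\C)[C@@H]2OC(C)(C)O[C@@H]2C=C(C)C)C=C(OC)CC(OC)=C1 | intermediate
13 | lithium 2‑chloro‑1‑methoxy‑1‑(1‑Ch‑3,5‑dimethoxycyclohexa‑2,5‑dien‑1‑yl)ethan‑1‑olate (both configurations at the hemiketal carbon) | [Li+].[O-]C(CCl)(OC)C1(C/C=C(\C)CC/C=C(\C)CC/C=C(\C)[C@@H]2OC(C)(C)O[C@@H]2C=C(C)C)C=C(OC)CC(OC)=C1 | intermediate (not isolated)
14 | 2‑chloro‑1‑(1‑Ch‑3,5‑dimethoxycyclohexa‑2,5‑dien‑1‑yl)ethan‑1‑one | ClCC(=O)C1(C/C=C(\C)CC/C=C(\C)CC/C=C(\C)[C@@H]2OC(C)(C)O[C@@H]2C=C(C)C)C=C(OC)CC(OC)=C1 | intermediate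
15 | 5‑(chloroacetyl)‑5‑Ch‑cyclohexane‑1,3‑dione | ClCC(=O)C1(C/C=C(\C)CC/C=C(\C)CC/C=C(\C)[C@@H]2OC(C)(C)O[C@@H]2C=C(C)C)CC(=O)CC(=O)C1 | intermediate
16 | 1‑Ch‑bicyclo[2.2.2]octane‑2,5,8‑trione | O=C1CC2C(=O)CC1(C/C=C(\C)CC/C=C(\C)CC/C=C(\C)[C@@H]3OC(C)(C)O[C@@H]3C=C(C)C)CC2=O | intermediate
17 | 2‑[(1R)‑1‑Ch‑2,5‑dioxocyclohexyl]acetic acid | OC(=O)C[C@@]1(C/C=C(\C)CC/C=C(\C)CC/C=C(\C)[C@@H]2OC(C)(C)O[C@@H]2C=C(C)C)CC(=O)CCC1=O | intermediate
18 | methyl 2‑[(1R)‑1‑Ch‑2,5‑dioxocyclohexyl]acetate | COC(=O)C[C@@]1(C/C=C(\C)CC/C=C(\C)CC/C=C(\C)[C@@H]2OC(C)(C)O[C@@H]2C=C(C)C)CC(=O)CCC1=O | intermediate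
19 | methyl 2‑[(1R)‑1‑Ch‑2,5‑bis(trimethylsilyloxy)cyclohexa‑2,4‑dien‑1‑yl]acetate | COC(=O)C[C@@]1(C/C=C(\C)CC/C=C(\C)CC/C=C(\C)[C@@H]2OC(C)(C)O[C@@H]2C=C(C)C)CC(O[Si](C)(C)C)=CC=C1O[Si](C)(C)C | intermediate (not isolated)
20 | methyl 2‑[(1R)‑1‑Ch‑2,5‑dioxocyclohex‑3‑en‑1‑yl]acetate | COC(=O)C[C@@]1(C/C=C(\C)CC/C=C(\C)CC/C=C(\C)[C@@H]2OC(C)(C)O[C@@H]2C=C(C)C)CC(=O)C=CC1=O | intermediate
21 | methyl 2‑[(1R)‑1‑[(2E,6E,10E,12S,13R)‑12,13‑dihydroxy‑3,7,11,15‑tetramethylhexadeca‑2,6,10,14‑tetraen‑1‑yl]‑2,5‑dioxocyclohex‑3‑en‑1‑yl]acetate (CNP0122011.2) | COC(=O)C[C@@]1(C/C=C(\C)CC/C=C(\C)CC/C=C(\C)[C@H](O)[C@H](O)C=C(C)C)CC(=O)C=CC1=O | target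

## Step count and least certain steps

Total: 14 steps. Longest linear sequence: 14 steps from farnesyl acetate 1; the arene 10 enters as a second commercial input at step 7.

**Step 11 (key step).** The most likely failure is lack of turnover: the enzyme may not bind a substrate with a C20 lipophilic substituent on the distal bridgehead and an extra ketone in the third bridge, or the substrate may not dissolve in buffer. The second risk is hydration of the wrong or of both enantiotopic carbonyls. Fallback (sets out from 9, returns at 21): commercial 1,4‑dioxaspiro[4.5]dec‑6‑en‑8‑one is alkylated at C9 with methyl bromoacetate (LiN(iPr)2, THF, −78 °C) to methyl 2‑(8‑oxo‑1,4‑dioxaspiro[4.5]dec‑6‑en‑9‑yl)acetate F1, whose ketone can enolise only toward the substituted carbon. Its tributyltin dienolate, methyl 2‑[8‑(tributylstannyloxy)‑1,4‑dioxaspiro[4.5]deca‑6,8‑dien‑9‑yl]acetate F2 (LiN(SiMe3)2, then Bu3SnCl), is alkylated with 9 under catalysis by (salen)CrCl. This is the enantioselective alkylation of tin enolates of α‑substituted cyclic ketones with allylic bromides; the catalyst antipode is chosen for 5R. The product is methyl 2‑[(9R)‑9‑Ch‑8‑oxo‑1,4‑dioxaspiro[4.5]dec‑6‑en‑9‑yl]acetate F3. Aqueous HCl in THF then removes the dioxolane and the acetonide together and gives 21. This gives up the symmetry idea but keeps the SN2 union with 9.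

**Step 8.** The carbenoid may decompose faster than it adds to the hindered, neopentyl‑type ester, leaving 12 unchanged, or the adduct may collapse before the quench and add a second equivalent. Fallback (sets out from 12, returns at 15): saponification (LiOH, aq. THF–MeOH) gives 1‑Ch‑3,5‑dimethoxycyclohexa‑2,5‑diene‑1‑carboxylic acid F4. Activation as the mixed anhydride (i‑BuOCOCl, N‑methylmorpholine) and diazomethane give 2‑diazo‑1‑(1‑Ch‑3,5‑dimethoxycyclohexa‑2,5‑dien‑1‑yl)ethan‑1‑one F5 (first stage of an Arndt–Eistert sequence). Dilute HCl in THF then turns the diazoketone into the chloromethyl ketone and hydrolyses both enol ethers in one operation, giving 15.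

**Step 10.** The enolate may react at oxygen or with a second molecule, or the strained product may be opened by the base. Fallback: if the bicycle cannot be closed, the symmetry plan is left at this point and the material is made by the fallback given for step 11, from 9 to 21; this makes no compound of its own (F0).

**Step 7.** The methyl ester may undergo ammonolysis or over‑reduction, and residual metal may transfer an electron to the allylic bromide (reductive coupling instead of alkylation). Fallback (sets out from 10 and 9, returns at 12): reduction and alkylation are separated. Birch reduction of 10 with protonation (K, NH3, t‑BuOH 2 equiv; NH4Cl) gives methyl 3,5‑dimethoxycyclohexa‑2,5‑diene‑1‑carboxylate F6. Its lithium enolate (LiN(iPr)2, THF, −78 °C) is then alkylated with 9 in the absence of ammonia and metal to give 12.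

**Step 3.** Facial and anti selectivity may erode with the α‑branched enal, and the β‑silyl alcohol may undergo Peterson‑type elimination before it is oxidised. Fallback (sets out from 2, returns at 6, and skips step 2): iridium‑catalysed transfer‑hydrogenative anti‑(α‑acyloxy)allylation from the alcohol oxidation level. Conditions: 2, prop‑2‑ene‑1,1‑diyl dibenzoate, [Ir(cod)Cl]2, SEGPHOS (antipode chosen for 12′S), 4‑cyano‑3‑nitrobenzoic acid, K3PO4, THF, 60 °C. The product is (2E,6E,10E,12S,13R)‑13‑(benzoyloxy)‑12‑hydroxy‑3,7,11‑trimethylpentadeca‑2,6,10,14‑tetraen‑1‑yl acetate F7; K2CO3 in MeOH then removes benzoate and acetate to give 6.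

## Further compounds

F1 | step 11 | methyl 2‑(8‑oxo‑1,4‑dioxaspiro[4.5]dec‑6‑en‑9‑yl)acetate (racemic) | COC(=O)CC1CC2(OCCO2)C=CC1=O
F2 | step 11 | methyl 2‑[8‑(tributylstannyloxy)‑1,4‑dioxaspiro[4.5]deca‑6,8‑dien‑9‑yl]acetate | COC(=O)CC1=C(O[Sn](CCCC)(CCCC)CCCC)C=CC2(OCCO2)C1
F3 | step 11 | methyl 2‑[(9R)‑9‑Ch‑8‑oxo‑1,4‑dioxaspiro[4.5]dec‑6‑en‑9‑yl]acetate | COC(=O)C[C@@]1(C/C=C(\C)CC/C=C(\C)CC/C=C(\C)[C@@H]3OC(C)(C)O[C@@H]3C=C(C)C)CC2(OCCO2)C=CC1=O
F4 | step 8 | 1‑Ch‑3,5‑dimethoxycyclohexa‑2,5‑diene‑1‑carboxylic acid | OC(=O)C1(C/C=C(\C)CC/C=C(\C)CC/C=C(\C)[C@@H]2OC(C)(C)O[C@@H]2C=C(C)C)C=C(OC)CC(OC)=C1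
F5 | step 8 | 2‑diazo‑1‑(1‑Ch‑3,5‑dimethoxycyclohexa‑2,5‑dien‑1‑yl)ethan‑1‑one | [N-]=[N+]=CC(=O)C1(C/C=C(\C)CC/C=C(\C)CC/C=C(\C)[C@@H]2OC(C)(C)O[C@@H]2C=C(C)C)C=C(OC)CC(OC)=C1
F0 | step 10 | none | none
F6 | step 7 | methyl 3,5‑dimethoxycyclohexa‑2,5‑diene‑1‑carboxylate | COC(=O)C1C=C(OC)CC(OC)=C1
F7 | step 3 | (2E,6E,10E,12S,13R)‑13‑(benzoyloxy)‑12‑hydroxy‑3,7,11‑trimethylpentadeca‑2,6,10,14‑tetraen‑1‑yl acetate | CC(=O)OC/C=C(\C)CC/C=C(\C)CC/C=C(\C)[C@H](O)[C@H](OC(=O)c1ccccc1)C=C
A1 | alternative 1 | methyl (2,5‑dihydroxyphenyl)acetate (methyl homogentisate) | COC(=O)Cc1cc(O)ccc1O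
A2 | alternative 1 | methyl 2‑(1‑Ch‑2,5‑dioxocyclohex‑3‑en‑1‑yl)acetate, both configurations at the ring quaternary carbon | COC(=O)CC1(C/C=C(\C)CC/C=C(\C)CC/C=C(\C)[C@@H]2OC(C)(C)O[C@@H]2C=C(C)C)CC(=O)C=CC1=O
A3 | alternative 2 | Ch 5,5‑dimethoxy‑1‑(2‑methoxy‑2‑oxoethyl)‑2‑oxocyclohex‑3‑ene‑1‑carboxylate (racemic at the ring carbon) | COC(=O)CC1(C(=O)OC/C=C(\C)CC/C=C(\C)CC/C=C(\C)[C@@H]2OC(C)(C)O[C@@H]2C=C(C)C)CC(OC)(OC)C=CC1=O
A4 | alternative 2 | methyl 2‑[(1R)‑1‑Ch‑5,5‑dimethoxy‑2‑oxocyclohex‑3‑en‑1‑yl]acetate | COC(=O)C[C@@]1(C/C=C(\C)CC/C=C(\C)CC/C=C(\C)[C@@H]2OC(C)(C)O[C@@H]2C=C(C)C)CC(OC)(OC)C=CC1=O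
A5 | alternative 3 | methyl (1R)‑2‑Ch‑4‑oxocyclohex‑2‑en‑1‑yl propanedioate | COC(=O)CC(=O)O[C@@H]1CCC(=O)C=C1C/C=C(\C)CC/C=C(\C)CC/C=C(\C)[C@@H]2OC(C)(C)O[C@@H]2C=C(C)C
A6 | alternative 3 | methyl (3aR,7aR)‑3a‑Ch‑2,5‑dioxooctahydro‑1‑benzofuran‑3‑carboxylate (cis‑fused, both configurations at C3) | COC(=O)C1C(=O)O[C@@H]2CCC(=O)C[C@]12C/C=C(\C)CC/C=C(\C)CC/C=C(\C)[C@@H]3OC(C)(C)O[C@@H]3C=C(C)C
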